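The route rests on folding the side chain into a temporary 5,6-dihydro-2H-pyran running through O-1′, C1′, C2′, C3′, C4′ and C5′ (C1′ is the carbinol carbon, C4′ bears CH2OH). Since C3′=C4′ is then created within a six-membered ring, C2′ and C5′ are forced cis. A single hetero-Diels–Alder reaction of (S)-glyceraldehyde acetonide with a geometrically defined (1Z)-1-methoxy-2-(silyloxymethyl)buta-1,3-diene forms C1′–C2′ and a disposable O–C5′ bond and sets (R)-C1′ by Felkin–Anh control. Afterwards the O–C5′ bond is cleaved reductively, C5′ is joined to farnesyl C1 through a sulfone, and the dioxolane is converted into the furanone ring.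

Key step: step 5

Remarks on the chemistry
- Assumption: commercial (S)-glyceraldehyde acetonide (8) is depolymerised by distillation just before use; a cis/trans mixture at the acetal carbon of 9 is of no consequence because that centre is oxidised in step 6.
- Stereochemical bookkeeping: the target carbinol is (R). Felkin–Anh addition to the (S)-aldehyde gives the anti adduct, (6R) in the pyran. The priority order O > dioxolane or furanone carbon > C2′ > H holds throughout, so the descriptor stays (R) to the end.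
- Precursor design: the silyl ether on the diene is TBDPS, because it has to pass Jones oxidation, i-Bu2AlH and an acidic acetonide cleavage. The enol ether geometry (methoxy trans to vinyl) is fixed by construction rather than by a carbonyl olefination, so that all of the diene can reach the reactive s-cis conformation.

Step 1
Reactants: 1 prop-2-yn-1-ol
Product: 3 (2Z)-2-(iodomethylidene)but-3-en-1-ol, via cyclic alkenylmagnesium alkoxide 2 (not isolated)
Conditions: vinylmagnesium bromide (3 equiv), CuI (10 mol %), THF, −10 °C to rt; then I2, THF, −20 to 0 °C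
Reagents that add atoms: vinylmagnesium bromide, C=C[Mg]Br; iodine, II
Why: Alkoxide-directed anti-carbomagnesiation of the propargylic alkoxide, catalysed by monovalent copper, puts the vinyl group on the internal carbon and magnesium on the terminal carbon cis to CH2O in a five-membered chelate, and iodinolysis with retention should leave iodine cis to CH2OH.

Step 2
Reactants: 3 (2Z)-2-(iodomethylidene)but-3-en-1-ol
Product: 4 tert-butyl{[(2Z)-2-(iodomethylidene)but-3-en-1-yl]oxy}diphenylsilane
Conditions: TBDPSCl, imidazole, CH2Cl2, 0 °C to rt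
Reagents that add atoms: tert-butyl(chloro)diphenylsilane, CC(C)(C)[Si](Cl)(c1ccccc1)c1ccccc1
Why: Routine silylation of a primary alcohol, which the alkenyl iodide tolerates.

Step 3
Reactants: 4 tert-butyl{[(2Z)-2-(iodomethylidene)but-3-en-1-yl]oxy}diphenylsilane
Product: 5 tert-butyl{[(2Z)-2-(methoxymethylidene)but-3-en-1-yl]oxy}diphenylsilane, that is (1Z)-1-methoxy-2-[(tert-butyldiphenylsilyloxy)methyl]buta-1,3-diene with methoxy trans to vinyl
Conditions: CuI (10 mol %), 3,4,7,8-tetramethyl-1,10-phenanthroline (20 mol %), Cs2CO3, MeOH (5 equiv), toluene, 80 °C, sealed tube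
Reagents that add atoms: methanol, CO
Why: Ullmann-type C–O coupling of an alkenyl iodide with an alcohol under catalysis by monovalent copper proceeds with retention of alkene geometry, so methoxy should end up cis to CH2OTBDPS and trans to the vinyl group, and the fully substituted neighbouring carbon rules out elimination.

Step 4
Reactants: 6 (2E,6E)-farnesyl bromide
Product: 7 {[(2E,6E)-3,7,11-trimethyldodeca-2,6,10-trien-1-yl]sulfonyl}benzene (farnesyl phenyl sulfone)
Conditions: PhSO2Na, DMF, rt
Reagents that add atoms: sodium benzenesulfinate, [Na+].[O-]S(=O)c1ccccc1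
Why: SN2 S-alkylation of the sulfinate by the primary allylic bromide should keep both trisubstituted alkenes in place.

Step 5
Reactants: 8 (4S)-2,2-dimethyl-1,3-dioxolane-4-carbaldehyde; 5 (1Z)-1-methoxy-2-[(tert-butyldiphenylsilyloxy)methyl]buta-1,3-diene
Product: 9 (2S,6R)-3-[(tert-butyldiphenylsilyloxy)methyl]-6-[(4S)-2,2-dimethyl-1,3-dioxolan-4-yl]-2-methoxy-5,6-dihydro-2H-pyran (2,6-cis)
Conditions: 8 (1.0 equiv), 5 (1.3 equiv), Eu(fod)3 (5 mol %), CH2Cl2 (concentrated), rt, 2–4 d
Reagents that add atoms: none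
Why: The aldehyde carbonyl, activated by the trivalent europium centre of Eu(fod)3, adds across the diene termini in a concerted but asynchronous [4+2] hetero-Diels–Alder cycloaddition, the unsubstituted diene terminus (future C2′) bonding to the carbonyl carbon (C1′) and the carbonyl oxygen to the methoxy-bearing carbon (future C5′); the closest known reaction type is the Lewis-acid-promoted cycloaddition of 1-methoxybuta-1,3-dienes with glyceraldehyde acetonide to give 2-methoxy-5,6-dihydro-2H-pyrans. The single ring, the 5,6-dihydro-2H-pyran through O-1′ and C1′ to C5′, is closed intermolecularly by the cycloaddition itself, both ring bonds (C1′–C2′ and O–C5′) being made in the same step. The C1′ stereocentre (pyran C6) is controlled by the dioxolane stereocentre: Felkin–Anh attack on the carbonyl face anti to the dioxolane C–O bond should give the anti adduct with (R)-C1′. The acetal stereocentre (pyran C2) is set by the endo preference of the lanthanide-promoted reaction (2,6-cis expected), but either epimer serves because this centre is oxidised away in step 6. The step needs regioselectivity, which the methoxy donor secures by placing the largest HOMO coefficient on the unsubstituted terminus, and facial selectivity, which the α-oxygen of the aldehyde secures; the cis arrangement of C2′ and C5′ across C3′=C4′ needs no control because that alkene is formed inside the six-membered ring.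

Step 6
Reactants: 9 (2S,6R)-3-[(tert-butyldiphenylsilyloxy)methyl]-6-[(4S)-2,2-dimethyl-1,3-dioxolan-4-yl]-2-methoxy-5,6-dihydro-2H-pyran
Product: 10 (6R)-3-[(tert-butyldiphenylsilyloxy)methyl]-6-[(4S)-2,2-dimethyl-1,3-dioxolan-4-yl]-5,6-dihydro-2H-pyran-2-one
Conditions: CrO3, H2SO4, H2O, acetone, 0 °C, 20–30 min; i-PrOH quench
Reagents that add atoms: water, O
Why: Jones oxidation of a cyclic methyl acetal (hydrolysis to the lactol and immediate oxidation by hexavalent chromium) is a known way from 2-alkoxy-5,6-dihydro-2H-pyrans to 5,6-dihydro-2H-pyran-2-ones, acetone at 0 °C should shield the isopropylidene group, and the ring stays closed so that C2′ and C5′ remain cis.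

Step 7
Reactants: 10 (6R)-3-[(tert-butyldiphenylsilyloxy)methyl]-6-[(4S)-2,2-dimethyl-1,3-dioxolan-4-yl]-5,6-dihydro-2H-pyran-2-one
Product: 12 (2E,5R)-2-[(tert-butyldiphenylsilyloxy)methyl]-5-[(4S)-2,2-dimethyl-1,3-dioxolan-4-yl]pent-2-ene-1,5-diol (C1 cis to C4 across the alkene), via lactol 11 (not isolated)
Conditions: i-Bu2AlH (4 equiv), CH2Cl2, −78 to 0 °C; aq. potassium sodium tartrate
Reagents that add atoms: none
Why: 1,2-Reduction of the unsaturated lactone by i-Bu2AlH through the lactol cleaves the disposable O–C5′ bond and leaves C5′ as CH2OH cis to C2′ while the other allylic oxygen stays silylated, so the two CH2O groups on C4′ are differentiated without further steps.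

Step 8
Reactants: 12 (2E,5R)-2-[(tert-butyldiphenylsilyloxy)methyl]-5-[(4S)-2,2-dimethyl-1,3-dioxolan-4-yl]pent-2-ene-1,5-diol
Product: 13 (1R,3Z)-5-bromo-4-[(tert-butyldiphenylsilyloxy)methyl]-1-[(4S)-2,2-dimethyl-1,3-dioxolan-4-yl]pent-3-en-1-ol
Conditions: CBr4 (1.15 equiv), PPh3 (1.2 equiv), CH2Cl2, −30 to 0 °C; crude product used at once
Reagents that add atoms: tetrabromomethane, BrC(Br)(Br)Br
Why: Appel bromination is far faster at the primary allylic hydroxyl than at the hindered secondary one flanked by the dioxolane and proceeds by SN2 under neutral conditions without allylic transposition.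

Step 9
Reactants: 13 (1R,3Z)-5-bromo-4-[(tert-butyldiphenylsilyloxy)methyl]-1-[(4S)-2,2-dimethyl-1,3-dioxolan-4-yl]pent-3-en-1-ol
Product: 14 tert-butyl{[(1R,3Z)-5-bromo-4-[(tert-butyldiphenylsilyloxy)methyl]-1-[(4S)-2,2-dimethyl-1,3-dioxolan-4-yl]pent-3-en-1-yl]oxy}dimethylsilane
Conditions: TBSOTf, 2,6-lutidine, CH2Cl2, −78 °C
Reagents that add atoms: tert-butyldimethylsilyl trifluoromethanesulfonate, CC(C)(C)[Si](C)(C)OS(=O)(=O)C(F)(F)F
Why: Silylation with a silyl triflate and a hindered base is fast at −78 °C, so the allylic bromide and the acetonide should be untouched, and capping C1′–OH removes the nucleophile that could close a ring onto C5′ in the next step.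

Step 10
Reactants: 7 farnesyl phenyl sulfone; 14 tert-butyl{[(1R,3Z)-5-bromo-4-[(tert-butyldiphenylsilyloxy)methyl]-1-[(4S)-2,2-dimethyl-1,3-dioxolan-4-yl]pent-3-en-1-yl]oxy}dimethylsilane
Product: 16 (4S)-4-[(1R,3E,7E,11E)-6-(benzenesulfonyl)-1-[(tert-butyldimethylsilyl)oxy]-4-[(tert-butyldiphenylsilyloxy)methyl]-8,12,16-trimethylheptadeca-3,7,11,15-tetraen-1-yl]-2,2-dimethyl-1,3-dioxolane as both C6 epimers, via lithiated sulfone 15 (not isolated)
Conditions: 7 (1.1 equiv), n-BuLi, THF, −78 °C; then 14, −78 to −20 °C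
Reagents that add atoms: none
Why: α-Alkylation of the sulfone-stabilised allylic carbanion with the primary allylic bromide (Julia-type sulfone coupling) forms the C5′–farnesyl C1 bond by SN2 without disturbing either neighbouring trisubstituted alkene, and the new sulfone-bearing centre is removed in the next step.

Step 11
Reactants: 16 the coupled sulfone
Product: 17 (4S)-4-[(1R,3E,7E,11E)-1-[(tert-butyldimethylsilyl)oxy]-4-[(tert-butyldiphenylsilyloxy)methyl]-8,12,16-trimethylheptadeca-3,7,11,15-tetraen-1-yl]-2,2-dimethyl-1,3-dioxolane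
Conditions: PdCl2(dppp) (5 mol %), LiBHEt3 (2.5 equiv), THF, 0 °C
Reagents that add atoms: none
Why: Reductive desulfonylation of an allylic sulfone through a π-allyl complex (zerovalent palladium formed in situ) delivers hydride to the less hindered, sulfone-bearing terminus with retention of the (E)-trisubstituted alkene, and silyl ethers and acetonide are inert to LiBHEt3 at 0 °C.

Step 12
Reactants: 17 the desulfonylated acetonide
Product: 18 (2S,3R,5E,9E,13E)-3-[(tert-butyldimethylsilyl)oxy]-6-[(tert-butyldiphenylsilyloxy)methyl]-10,14,18-trimethylnonadeca-5,9,13,17-tetraene-1,2-diol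
Conditions: PPTS (0.3 equiv), MeOH, 40 °C
Reagents that add atoms: none
Why: Acid-catalysed transketalisation to methanol removes the terminal isopropylidene acetal under conditions that the hindered secondary TBS ether, the TBDPS ether and the trisubstituted alkenes should tolerate.

Step 13
Reactants: 18 the 1,2-diol
Product: 19 (2S,3R,5E,9E,13E)-3-[(tert-butyldimethylsilyl)oxy]-6-[(tert-butyldiphenylsilyloxy)methyl]-2-hydroxy-10,14,18-trimethylnonadeca-5,9,13,17-tetraen-1-yl (diethoxyphosphoryl)acetate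
Conditions: (EtO)2P(O)CH2CO2H (1.1 equiv), DCC, DMAP (cat.), CH2Cl2, 0 °C
Reagents that add atoms: diethylphosphonoacetic acid, CCOP(=O)(CC(=O)O)OCC
Why: Steglich esterification should acylate the primary hydroxyl selectively because the secondary one is crowded by the adjacent silyloxy-bearing carbon.

Step 14
Reactants: 19 the hydroxy phosphonoacetate
Product: 20 (3R,5E,9E,13E)-3-[(tert-butyldimethylsilyl)oxy]-6-[(tert-butyldiphenylsilyloxy)methyl]-10,14,18-trimethyl-2-oxononadeca-5,9,13,17-tetraen-1-yl (diethoxyphosphoryl)acetate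
Conditions: Dess–Martin periodinane, CH2Cl2, 0 °C to rt
Reagents that add atoms: none
Why: Dess–Martin oxidation converts the remaining secondary alcohol into the ketone under nearly neutral conditions that spare alkenes, silyl ethers and the phosphonate and should not epimerise C1′.

Step 15
Reactants: 20 the keto phosphonoacetate
Product: 21 4-[(1R,3E,7E,11E)-1-[(tert-butyldimethylsilyl)oxy]-4-[(tert-butyldiphenylsilyloxy)methyl]-8,12,16-trimethylheptadeca-3,7,11,15-tetraen-1-yl]furan-2(5H)-one
Conditions: LiCl, i-Pr2NEt, MeCN, 0 °C to rt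
Reagents that add atoms: none
Why: Intramolecular Horner–Wadsworth–Emmons olefination under Masamune–Roush conditions closes the furan-2(5H)-one, the ketone carbon (former dioxolane C4) becoming ring carbon C4 and the former dioxolane CH2 ring carbon C5, and the weak amine base should not enolise the ketone toward C1′.

Step 16
Reactants: 21 the bis-silyl butenolide
Product: 22 Hippolide C, 4-[(1R,3E,7E,11E)-1-hydroxy-4-(hydroxymethyl)-8,12,16-trimethylheptadeca-3,7,11,15-tetraen-1-yl]furan-2(5H)-one
Conditions: HF·pyridine, pyridine, THF, 0 °C to rt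
Reagents that add atoms: none
Why: Fluoride-mediated cleavage of both silyl ethers under buffered, mildly acidic conditions should free the C1′ hydroxyl and the CH2OH on C4′ without opening or isomerising the base-sensitive butenolide.

Compound list
1 | prop-2-yn-1-ol | C#CCO | starting material
2 | 4-ethenyl-2,5-dihydro-1,2-oxamagnesole (cyclic alkenylmagnesium alkoxide) | C=CC1=C[Mg]OC1 | intermediate
3 | (2Z)-2-(iodomethylidene)but-3-en-1-ol | OC/C(C=C)=C\I | intermediate
4 | tert-butyl{[(2Z)-2-(iodomethylidene)but-3-en-1-yl]oxy}diphenylsilane | I/C=C(\CO[Si](c1ccccc1)(c2ccccc2)C(C)(C)C)C=C | intermediate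
5 | (1Z)-1-methoxy-2-[(tert-butyldiphenylsilyloxy)methyl]buta-1,3-diene (methoxy trans to vinyl) | CO/C=C(\CO[Si](c1ccccc1)(c2ccccc2)C(C)(C)C)C=C | intermediate
6 | (2E,6E)-farnesyl bromide | CC(C)=CCC/C(C)=C/CC/C(C)=C/CBr | starting material
7 | {[(2E,6E)-3,7,11-trimethyldodeca-2,6,10-trien-1-yl]sulfonyl}benzene | CC(C)=CCC/C(C)=C/CC/C(C)=C/CS(=O)(=O)c1ccccc1 | intermediate
8 | (4S)-2,2-dimethyl-1,3-dioxolane-4-carbaldehyde | O=C[C@@H]1COC(C)(C)O1 | starting material
9 | (2S,6R)-3-[(tert-butyldiphenylsilyloxy)methyl]-6-[(4S)-2,2-dimethyl-1,3-dioxolan-4-yl]-2-methoxy-5,6-dihydro-2H-pyran | CO[C@H]1O[C@H](CC=C1CO[Si](c2ccccc2)(c3ccccc3)C(C)(C)C)[C@@H]4COC(C)(C)O4 | intermediate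
10 | (6R)-3-[(tert-butyldiphenylsilyloxy)methyl]-6-[(4S)-2,2-dimethyl-1,3-dioxolan-4-yl]-5,6-dihydro-2H-pyran-2-one | O=C1O[C@H](CC=C1CO[Si](c2ccccc2)(c3ccccc3)C(C)(C)C)[C@@H]4COC(C)(C)O4 | intermediate
11 | (6R)-3-[(tert-butyldiphenylsilyloxy)methyl]-6-[(4S)-2,2-dimethyl-1,3-dioxolan-4-yl]-5,6-dihydro-2H-pyran-2-ol (lactol, present as its aluminium alkoxide, both C2 epimers) | OC1O[C@H](CC=C1CO[Si](c2ccccc2)(c3ccccc3)C(C)(C)C)[C@@H]4COC(C)(C)O4 | intermediate
12 | (2E,5R)-2-[(tert-butyldiphenylsilyloxy)methyl]-5-[(4S)-2,2-dimethyl-1,3-dioxolan-4-yl]pent-2-ene-1,5-diol | OC/C(CO[Si](c1ccccc1)(c2ccccc2)C(C)(C)C)=C\C[C@@H](O)[C@@H]3COC(C)(C)O3 | intermediate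
13 | (1R,3Z)-5-bromo-4-[(tert-butyldiphenylsilyloxy)methyl]-1-[(4S)-2,2-dimethyl-1,3-dioxolan-4-yl]pent-3-en-1-ol | BrC/C(CO[Si](c1ccccc1)(c2ccccc2)C(C)(C)C)=C\C[C@@H](O)[C@@H]3COC(C)(C)O3 | intermediate
14 | tert-butyl{[(1R,3Z)-5-bromo-4-[(tert-butyldiphenylsilyloxy)methyl]-1-[(4S)-2,2-dimethyl-1,3-dioxolan-4-yl]pent-3-en-1-yl]oxy}dimethylsilane | BrC/C(CO[Si](c1ccccc1)(c2ccccc2)C(C)(C)C)=C\C[C@@H](O[Si](C)(C)C(C)(C)C)[C@@H]3COC(C)(C)O3 | intermediate
15 | [(2E,6E)-1-(benzenesulfonyl)-3,7,11-trimethyldodeca-2,6,10-trien-1-yl]lithium | CC(C)=CCC/C(C)=C/CC/C(C)=C/C([Li])S(=O)(=O)c1ccccc1 | intermediate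
16 | (4S)-4-[(1R,3E,7E,11E)-6-(benzenesulfonyl)-1-[(tert-butyldimethylsilyl)oxy]-4-[(tert-butyldiphenylsilyloxy)methyl]-8,12,16-trimethylheptadeca-3,7,11,15-tetraen-1-yl]-2,2-dimethyl-1,3-dioxolane (both C6 epimers) | CC(C)=CCC/C(C)=C/CC/C(C)=C/C(C/C(CO[Si](c1ccccc1)(c2ccccc2)C(C)(C)C)=C\C[C@@H](O[Si](C)(C)C(C)(C)C)[C@@H]3COC(C)(C)O3)S(=O)(=O)c4ccccc4 | intermediate
17 | (4S)-4-[(1R,3E,7E,11E)-1-[(tert-butyldimethylsilyl)oxy]-4-[(tert-butyldiphenylsilyloxy)methyl]-8,12,16-trimethylheptadeca-3,7,11,15-tetraen-1-yl]-2,2-dimethyl-1,3-dioxolane | CC(C)=CCC/C(C)=C/CC/C(C)=C/CC/C(CO[Si](c1ccccc1)(c2ccccc2)C(C)(C)C)=C\C[C@@H](O[Si](C)(C)C(C)(C)C)[C@@H]3COC(C)(C)O3 | intermediate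
18 | (2S,3R,5E,9E,13E)-3-[(tert-butyldimethylsilyl)oxy]-6-[(tert-butyldiphenylsilyloxy)methyl]-10,14,18-trimethylnonadeca-5,9,13,17-tetraene-1,2-diol | CC(C)=CCC/C(C)=C/CC/C(C)=C/CC/C(CO[Si](c1ccccc1)(c2ccccc2)C(C)(C)C)=C\C[C@@H](O[Si](C)(C)C(C)(C)C)[C@@H](O)CO | intermediate
19 | (2S,3R,5E,9E,13E)-3-[(tert-butyldimethylsilyl)oxy]-6-[(tert-butyldiphenylsilyloxy)methyl]-2-hydroxy-10,14,18-trimethylnonadeca-5,9,13,17-tetraen-1-yl (diethoxyphosphoryl)acetate | CC(C)=CCC/C(C)=C/CC/C(C)=C/CC/C(CO[Si](c1ccccc1)(c2ccccc2)C(C)(C)C)=C\C[C@@H](O[Si](C)(C)C(C)(C)C)[C@@H](O)COC(=O)CP(=O)(OCC)OCC | intermediate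
20 | (3R,5E,9E,13E)-3-[(tert-butyldimethylsilyl)oxy]-6-[(tert-butyldiphenylsilyloxy)methyl]-10,14,18-trimethyl-2-oxononadeca-5,9,13,17-tetraen-1-yl (diethoxyphosphoryl)acetate | CC(C)=CCC/C(C)=C/CC/C(C)=C/CC/C(CO[Si](c1ccccc1)(c2ccccc2)C(C)(C)C)=C\C[C@@H](O[Si](C)(C)C(C)(C)C)C(=O)COC(=O)CP(=O)(OCC)OCC | intermediate
21 | 4-[(1R,3E,7E,11E)-1-[(tert-butyldimethylsilyl)oxy]-4-[(tert-butyldiphenylsilyloxy)methyl]-8,12,16-trimethylheptadeca-3,7,11,15-tetraen-1-yl]furan-2(5H)-one | CC(C)=CCC/C(C)=C/CC/C(C)=C/CC/C(CO[Si](c1ccccc1)(c2ccccc2)C(C)(C)C)=C\C[C@@H](O[Si](C)(C)C(C)(C)C)C3=CC(=O)OC3 | intermediate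
22 | Hippolide C, 4-[(1R,3E,7E,11E)-1-hydroxy-4-(hydroxymethyl)-8,12,16-trimethylheptadeca-3,7,11,15-tetraen-1-yl]furan-2(5H)-one | CC(C)=CCC/C(C)=C/CC/C(C)=C/CC/C(CO)=C\C[C@@H](O)C1=CC(=O)OC1 | target

Total step count: 16 steps.
Longest linear sequence: 15 steps (steps 1–3 and 5–16; step 4 is the one-step side branch).

Steps most likely to fail

Step 5. The cycloaddition of a diene carrying only one oxygen donor may be too slow at ambient pressure, the dienol ether may be hydrolysed by adventitious acid, or facial selectivity at the aldehyde may erode. Fallback: lactone 10 is reached without a cycloaddition, setting out from aldehyde 8. Reagent-controlled allylboration of 8 with (+)-B-allyldiisopinocampheylborane (Et2O, −78 °C; then NaOH, H2O2), matched with the Felkin preference, should give (1R)-1-[(4S)-2,2-dimethyl-1,3-dioxolan-4-yl]but-3-en-1-ol F1. Commercial methyl 2-(hydroxymethyl)acrylate is silylated (TBDPSCl, imidazole) to methyl 2-[(tert-butyldiphenylsilyloxy)methyl]prop-2-enoate F2 and saponified (LiOH, THF–H2O) to 2-[(tert-butyldiphenylsilyloxy)methyl]prop-2-enoic acid F3. Steglich esterification of F1 with F3 (DCC, DMAP) gives (1R)-1-[(4S)-2,2-dimethyl-1,3-dioxolan-4-yl]but-3-en-1-yl 2-[(tert-butyldiphenylsilyloxy)methyl]prop-2-enoate F4. Ring-closing metathesis with the second-generation Grubbs catalyst (toluene, 80 °C) then forms the trisubstituted alkene inside the lactone ring, so that C2′ and C5′ are again cis, and the route is rejoined at 10.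

Step 6. The strongly acidic oxidant may remove the isopropylidene group, or the ring may open transiently before oxidation is complete. Fallback: the lactone is bypassed, setting out from acetal 9. Buffered hydrolysis (PPTS, acetone–H2O, rt; acetone as solvent holds the acetonide in place) gives lactol 11, which is reduced through its open hydroxy-enal form under Luche conditions (NaBH4, CeCl3·7H2O, MeOH, −20 °C) directly to diol 12, where the route is rejoined. This makes no compound outside the compound list (F0).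

Step 8. The cis-configured 1,5-diol may undergo cyclodehydration to a dihydropyran under the phosphonium activation, the hydroxy bromide may ring-close on standing, or discrimination between the two hydroxyls may be incomplete. Fallback: setting out from diol 12, both hydroxyls are silylated (TBSOTf, 2,6-lutidine, CH2Cl2, −78 °C) to (4S)-4-[(1R,3E)-1,5-bis[(tert-butyldimethylsilyl)oxy]-4-[(tert-butyldiphenylsilyloxy)methyl]pent-3-en-1-yl]-2,2-dimethyl-1,3-dioxolane F5. The primary allylic TBS ether is then cleaved selectively (HF·pyridine, pyridine, THF, 0 °C) to (2E,5R)-5-[(tert-butyldimethylsilyl)oxy]-2-[(tert-butyldiphenylsilyloxy)methyl]-5-[(4S)-2,2-dimethyl-1,3-dioxolan-4-yl]pent-2-en-1-ol F6. Appel bromination (CBr4, PPh3, CH2Cl2, −20 °C) of F6, in which C1′–O is already masked, gives 14, where the route is rejoined.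

Further compounds
F1 | step 5 | (1R)-1-[(4S)-2,2-dimethyl-1,3-dioxolan-4-yl]but-3-en-1-ol | C=CC[C@@H](O)[C@@H]1COC(C)(C)O1
F2 | step 5 | methyl 2-[(tert-butyldiphenylsilyloxy)methyl]prop-2-enoate | C=C(CO[Si](c1ccccc1)(c2ccccc2)C(C)(C)C)C(=O)OC
F3 | step 5 | 2-[(tert-butyldiphenylsilyloxy)methyl]prop-2-enoic acid | C=C(CO[Si](c1ccccc1)(c2ccccc2)C(C)(C)C)C(=O)O
F4 | step 5 | (1R)-1-[(4S)-2,2-dimethyl-1,3-dioxolan-4-yl]but-3-en-1-yl 2-[(tert-butyldiphenylsilyloxy)methyl]prop-2-enoate | C=CC[C@@H](OC(=O)C(=C)CO[Si](c1ccccc1)(c2ccccc2)C(C)(C)C)[C@@H]3COC(C)(C)O3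
F0 | step 6 | none | none
F5 | step 8 | (4S)-4-[(1R,3E)-1,5-bis[(tert-butyldimethylsilyl)oxy]-4-[(tert-butyldiphenylsilyloxy)methyl]pent-3-en-1-yl]-2,2-dimethyl-1,3-dioxolane | CC(C)(C)[Si](C)(C)OC/C(CO[Si](c1ccccc1)(c2ccccc2)C(C)(C)C)=C\C[C@@H](O[Si](C)(C)C(C)(C)C)[C@@H]3COC(C)(C)O3
F6 | step 8 | (2E,5R)-5-[(tert-butyldimethylsilyl)oxy]-2-[(tert-butyldiphenylsilyloxy)methyl]-5-[(4S)-2,2-dimethyl-1,3-dioxolan-4-yl]pent-2-en-1-ol | OC/C(CO[Si](c1ccccc1)(c2ccccc2)C(C)(C)C)=C\C[C@@H](O[Si](C)(C)C(C)(C)C)[C@@H]3COC(C)(C)O3
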